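**Retrosynthetic overview**

- The strategy rests on the furan ring: its O1–C2 bond lies on the carbon that carries the benzoquinone ring, so furan C2, C3, C4 and C5 correspond to the CH2, the olefinic CH, the branch carbon and the CH2OH carbon of an open-chain (hydroxymethyl)alkenyl quinone.
- The furan is the only ring made and it is made last: quinone to o-quinone methide tautomerization, 5-exo O–C closure to the 2,5-dihydrofuran, then oxidation, a second tautomerization and a final oxidation in the same flask. The six-membered ring is bought as the arene.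
- The quinone precursor comes from the para-dimethoxyarene by oxidative demethylation after desilylation; the senecioate is put on the (S)-alcohol, which is obtained by Sharpless kinetic resolution.
- The carbon skeleton comes from an iodo-aldol of methyl propiolate with 4-methylpent-3-enal (Z-iodoalkene), Negishi coupling with 2,5-dimethoxybenzylzinc chloride, DIBAL-H reduction and primary silylation.

Key step: step 11

Remark on the chemistry: quinone and hydroquinone partners are assumed to exchange hydrogen quickly under base, so the ring closure is run with the oxidant already in the flask and the ring-closed hydroquinone is not isolated.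

**Route**

Step 1
Reactants: 1 4-methylpent-3-en-1-ol
Product: 2 4-methylpent-3-enal
Conditions: Dess–Martin periodinane (1.2 equiv), NaHCO3, CH2Cl2, 0 °C to rt; filtered solution used at once
Reagents that add atoms: none
Why: Dess–Martin oxidation takes the primary alcohol to the aldehyde without over-oxidation, and the bicarbonate buffer should keep the β,γ-double bond from moving into conjugation.

Step 2
Reactants: 3 methyl propiolate; 2 4-methylpent-3-enal
Product: 5 methyl (2Z)-2-(1-hydroxy-4-methylpent-3-en-1-yl)-3-iodoprop-2-enoate (racemic), via aluminium iodoallenolate 4 (not isolated)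
Conditions: Et2AlI (1.2 equiv), CH2Cl2, 0 °C, 30 min; then 2, −40 to 0 °C; aqueous Rochelle salt
Reagents that add atoms: diethylaluminium iodide, CC[Al](I)CC
Why: In this iodo-aldol (halo-Morita–Baylis–Hillman-type) reaction iodide adds to the propiolate to give the aluminium β-iodoallenolate, which attacks the aldehyde through its α-carbon under kinetic control so that iodine ends up cis to the ester (Z), the carbinol centre being formed as the racemate.

Step 3
Reactants: 6 2,5-dimethoxybenzyl chloride
Product: 7 (2,5-dimethoxybenzyl)zinc chloride (THF solution containing LiCl, titrated and used as such)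
Conditions: Zn dust (1.5 equiv), LiCl (1.5 equiv), THF, rt
Reagents that add atoms: zinc, [Zn]
Why: Direct insertion of zinc into the benzylic chloride, accelerated by LiCl, should give the benzylzinc chloride with little Wurtz homocoupling.

Step 4
Reactants: 5 methyl (2Z)-2-(1-hydroxy-4-methylpent-3-en-1-yl)-3-iodoprop-2-enoate; 7 (2,5-dimethoxybenzyl)zinc chloride (1.5 equiv)
Product: 8 methyl (2Z)-4-(2,5-dimethoxyphenyl)-2-(1-hydroxy-4-methylpent-3-en-1-yl)but-2-enoate (racemic)
Conditions: Pd(OAc)2 (2 mol%), SPhos (4 mol%), THF, rt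
Reagents that add atoms: none
Why: Negishi cross-coupling of the alkenyl iodide with the benzylzinc reagent goes with retention of alkene geometry, so the arylmethyl group ends up cis to the ester, and the phosphine-ligated palladium should couple faster than the organozinc is quenched by the free hydroxyl.

Step 5
Reactants: 8 methyl (2Z)-4-(2,5-dimethoxyphenyl)-2-(1-hydroxy-4-methylpent-3-en-1-yl)but-2-enoate
Product: 9 (2E)-2-[2-(2,5-dimethoxyphenyl)ethylidene]-6-methylhept-5-ene-1,3-diol (racemic; CH2OH cis to the arylmethyl group)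
Conditions: DIBAL-H (3.5 equiv), CH2Cl2, −78 to 0 °C; aqueous Rochelle salt
Reagents that add atoms: none
Why: DIBAL-H reduces the conjugated ester in 1,2 fashion to the primary allylic alcohol and leaves the alkenes and their geometry alone, the change of descriptor from Z to E coming only from the changed priorities.

Step 6
Reactants: 9 (2E)-2-[2-(2,5-dimethoxyphenyl)ethylidene]-6-methylhept-5-ene-1,3-diol
Product: 10 (2E)-1-{[tert-butyl(dimethyl)silyl]oxy}-2-[2-(2,5-dimethoxyphenyl)ethylidene]-6-methylhept-5-en-3-ol (racemic)
Conditions: TBSCl (1.05 equiv), imidazole (2 equiv), CH2Cl2, −20 to 0 °C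
Reagents that add atoms: tert-butyl(chloro)dimethylsilane, CC(C)(C)[Si](C)(C)Cl
Why: Silylation with one equivalent of the silyl chloride at low temperature selects the unhindered primary hydroxyl over the secondary allylic one.

Step 7
Reactants: 10 (2E)-1-{[tert-butyl(dimethyl)silyl]oxy}-2-[2-(2,5-dimethoxyphenyl)ethylidene]-6-methylhept-5-en-3-ol (racemic)
Product: 11 (2E,3S)-1-{[tert-butyl(dimethyl)silyl]oxy}-2-[2-(2,5-dimethoxyphenyl)ethylidene]-6-methylhept-5-en-3-ol
Conditions: Ti(OiPr)4 (0.15 equiv), D-(−)-diisopropyl tartrate (0.2 equiv), t-BuOOH (0.6 equiv, decane solution), 4 Å MS, CH2Cl2, −20 °C, to about 60% conversion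
Reagents that add atoms: none
Why: In the Sharpless kinetic resolution the titanium D-(−)-tartrate catalyst should epoxidize the (R)-alcohol quickly to its anti epoxy alcohol while the mismatched (S)-alcohol is left behind, so that running slightly past half conversion should return the (S)-alcohol in high enantiomeric purity, the homoallylic prenyl alkene being epoxidized far more slowly.

Step 8
Reactants: 11 (2E,3S)-1-{[tert-butyl(dimethyl)silyl]oxy}-2-[2-(2,5-dimethoxyphenyl)ethylidene]-6-methylhept-5-en-3-ol; 12 3-methylbut-2-enoic acid (1.5 equiv)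
Product: 13 (2E,3S)-1-{[tert-butyl(dimethyl)silyl]oxy}-2-[2-(2,5-dimethoxyphenyl)ethylidene]-6-methylhept-5-en-3-yl 3-methylbut-2-enoate
Conditions: DCC (1.5 equiv), DMAP (0.2 equiv), CH2Cl2, 0 °C to rt
Reagents that add atoms: none
Why: Steglich esterification acylates the hydroxyl oxygen without touching the C–O bond, so the (S) configuration is kept, and the carbodiimide route avoids the ketene pathway that deconjugates senecioyl chloride.

Step 9
Reactants: 13 (2E,3S)-1-{[tert-butyl(dimethyl)silyl]oxy}-2-[2-(2,5-dimethoxyphenyl)ethylidene]-6-methylhept-5-en-3-yl 3-methylbut-2-enoate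
Product: 14 (2E,3S)-2-[2-(2,5-dimethoxyphenyl)ethylidene]-1-hydroxy-6-methylhept-5-en-3-yl 3-methylbut-2-enoate
Conditions: HF·pyridine, pyridine, THF, 0 °C to rt
Reagents that add atoms: none
Why: Pyridine-buffered HF cleaves the primary silyl ether without forming a free alkoxide, which should suppress 1,3-migration of the senecioyl group to the primary oxygen.

Step 10
Reactants: 14 (2E,3S)-2-[2-(2,5-dimethoxyphenyl)ethylidene]-1-hydroxy-6-methylhept-5-en-3-yl 3-methylbut-2-enoate
Product: 15 2-[(2E,4S)-3-(hydroxymethyl)-7-methyl-4-(3-methylbut-2-enoyloxy)octa-2,6-dien-1-yl]-1,4-benzoquinone (CH2OH cis to the quinonyl-CH2)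
Conditions: (NH4)2Ce(NO3)6 (2.5 equiv), MeCN/H2O 2:1, 0 °C, 15 min; cold extractive work-up, crude product taken on at once
Reagents that add atoms: water, O
Why: Oxidative demethylation of the para-dimethoxyarene by (NH4)2Ce(NO3)6 gives the 1,4-benzoquinone through the arene radical cation and attack of water, and it should be fast enough at 0 °C for the alkenes, the ester and the allylic alcohol to survive.

Step 11
Reactants: 15 2-[(2E,4S)-3-(hydroxymethyl)-7-methyl-4-(3-methylbut-2-enoyloxy)octa-2,6-dien-1-yl]-1,4-benzoquinone
Product: 21 (1S)-1-[5-(3,6-dioxocyclohexa-1,4-dien-1-yl)furan-3-yl]-4-methylpent-3-en-1-yl 3-methylbut-2-enoate, via o-quinone methide 16 (not isolated), via dihydrofuranyl hydroquinone 17 (not isolated), via dihydrofuranyl quinone 18 (not isolated), via furanylidene quinone methide 19 (not isolated), via furyl hydroquinone 20 (not isolated)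
Conditions: Ag2O (5 equiv), Et3N (0.5 equiv), MgSO4, CH2Cl2 (0.01 M), 0 °C to rt, dark
Reagents that add atoms: none
Why: Proposed new method: Et3N removes a proton from the quinonyl CH2 (allylic and vinylogous to the distal carbonyl) and O-protonation gives the hydroxy o-quinone methide 16, as in the known base-induced tautomerization of 2-prenyl-1,4-benzoquinones that normally ends in oxa-6π closure to 2H-chromenes. The cis-placed primary hydroxyl should then add to the exocyclic methide carbon in a 5-exo-trig oxa-conjugate addition (closest known type: trapping of o-quinone methides by tethered alcohols), which forms the future furan O1–C2 bond, closes the 2,5-dihydrofuran and rearomatizes the carbocycle to hydroquinone 17. The new ring CH is formed without any controlling element as both epimers, which is harmless because Ag2O oxidizes 17 to quinone 18 and the same tautomerization (through 19) removes this hydrogen together with one O–CH2 hydrogen to give the aromatic furan 20, which Ag2O finally oxidizes to 21. The step needs chemoselectivity for hydroxyl addition over oxa-6π closure, which the alkene geometry (CH2OH held next to the methide carbon and able to reach it from either methide geometry, whereas 6π closure needs the side chain syn to the carbonyl) and the irreversible oxidative drain to the furan should secure. The (S)-carbinol is not touched because neither acid nor strong base is present to ionize the allylic senecioate, and any open-chain hydroquinone formed by hydrogen exchange between quinone and hydroquinone partners is returned to 15 by the Ag2O.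

**Compound list**

1 | 4-methylpent-3-en-1-ol | CC(C)=CCCO | starting material
2 | 4-methylpent-3-enal | CC(C)=CCC=O | intermediate
3 | methyl propiolate | C#CC(=O)OC | starting material
4 | diethylaluminium 3-iodo-1-methoxypropa-1,2-dien-1-olate (aluminium β-iodoallenolate) | COC(O[Al](CC)CC)=C=CI | intermediate
5 | methyl (2Z)-2-(1-hydroxy-4-methylpent-3-en-1-yl)-3-iodoprop-2-enoate, racemic | COC(=O)/C(=C\I)C(O)CC=C(C)C | intermediate
6 | 2,5-dimethoxybenzyl chloride | COc1ccc(OC)c(CCl)c1 | starting material
7 | (2,5-dimethoxybenzyl)zinc chloride | COc1ccc(OC)c(C[Zn]Cl)c1 | intermediate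
8 | methyl (2Z)-4-(2,5-dimethoxyphenyl)-2-(1-hydroxy-4-methylpent-3-en-1-yl)but-2-enoate, racemic | COC(=O)/C(=C\Cc1cc(OC)ccc1OC)C(O)CC=C(C)C | intermediate
9 | (2E)-2-[2-(2,5-dimethoxyphenyl)ethylidene]-6-methylhept-5-ene-1,3-diol, racemic | OC/C(=C\Cc1cc(OC)ccc1OC)C(O)CC=C(C)C | intermediate
10 | (2E)-1-{[tert-butyl(dimethyl)silyl]oxy}-2-[2-(2,5-dimethoxyphenyl)ethylidene]-6-methylhept-5-en-3-ol, racemic | CC(C)(C)[Si](C)(C)OC/C(=C\Cc1cc(OC)ccc1OC)C(O)CC=C(C)C | intermediate
11 | (2E,3S)-1-{[tert-butyl(dimethyl)silyl]oxy}-2-[2-(2,5-dimethoxyphenyl)ethylidene]-6-methylhept-5-en-3-ol | CC(C)=CC[C@H](O)/C(CO[Si](C)(C)C(C)(C)C)=C/Cc1cc(OC)ccc1OC | intermediate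
12 | 3-methylbut-2-enoic acid | CC(C)=CC(=O)O | starting material
13 | (2E,3S)-1-{[tert-butyl(dimethyl)silyl]oxy}-2-[2-(2,5-dimethoxyphenyl)ethylidene]-6-methylhept-5-en-3-yl 3-methylbut-2-enoate | CC(C)=CC[C@H](OC(=O)C=C(C)C)/C(CO[Si](C)(C)C(C)(C)C)=C/Cc1cc(OC)ccc1OC | intermediate
14 | (2E,3S)-2-[2-(2,5-dimethoxyphenyl)ethylidene]-1-hydroxy-6-methylhept-5-en-3-yl 3-methylbut-2-enoate | CC(C)=CC[C@H](OC(=O)C=C(C)C)/C(CO)=C/Cc1cc(OC)ccc1OC | intermediate
15 | 2-[(2E,4S)-3-(hydroxymethyl)-7-methyl-4-(3-methylbut-2-enoyloxy)octa-2,6-dien-1-yl]-1,4-benzoquinone | CC(C)=CC[C@H](OC(=O)C=C(C)C)/C(CO)=C/CC1=CC(=O)C=CC1=O | intermediate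
16 | 4-hydroxy-6-[(2E,4S)-3-(hydroxymethyl)-7-methyl-4-(3-methylbut-2-enoyloxy)octa-2,6-dien-1-ylidene]cyclohexa-2,4-dien-1-one (o-quinone methide, methide geometry not fixed) | CC(C)=CC[C@H](OC(=O)C=C(C)C)/C(CO)=C/C=C1C=C(O)C=CC1=O | intermediate
17 | (1S)-1-[5-(2,5-dihydroxyphenyl)-2,5-dihydrofuran-3-yl]-4-methylpent-3-en-1-yl 3-methylbut-2-enoate (both epimers at the ring CH) | CC(C)=CC[C@H](OC(=O)C=C(C)C)C1=CC(c2cc(O)ccc2O)OC1 | intermediate
18 | (1S)-1-[5-(3,6-dioxocyclohexa-1,4-dien-1-yl)-2,5-dihydrofuran-3-yl]-4-methylpent-3-en-1-yl 3-methylbut-2-enoate (both epimers at the ring CH) | CC(C)=CC[C@H](OC(=O)C=C(C)C)C1=CC(C2=CC(=O)C=CC2=O)OC1 | intermediate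
19 | (1S)-1-[5-(3-hydroxy-6-oxocyclohexa-2,4-dien-1-ylidene)-2,5-dihydrofuran-3-yl]-4-methylpent-3-en-1-yl 3-methylbut-2-enoate (furanylidene quinone methide) | CC(C)=CC[C@H](OC(=O)C=C(C)C)C1=CC(=C2C=C(O)C=CC2=O)OC1 | intermediate
20 | (1S)-1-[5-(2,5-dihydroxyphenyl)furan-3-yl]-4-methylpent-3-en-1-yl 3-methylbut-2-enoate | CC(C)=CC[C@H](OC(=O)C=C(C)C)c1coc(-c2cc(O)ccc2O)c1 | intermediate
21 | (1S)-1-[5-(3,6-dioxocyclohexa-1,4-dien-1-yl)furan-3-yl]-4-methylpent-3-en-1-yl 3-methylbut-2-enoate (CNP0314322.1) | CC(C)=CC[C@H](OC(=O)C=C(C)C)c1coc(C2=CC(=O)C=CC2=O)c1 | target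

**Step count**

Total step count: 11.
Longest linear sequence: 10 steps (steps 1, 2 and 4 to 11, from 1 to 21); step 3 is a one-step side branch.

**Steps most likely to fail**

1. Step 11 (proposed new method). The methide may be consumed by oxa-6π closure through its carbonyl oxygen, by dimerization, or by loss of the senecioate from the extended enolates before the hydroxyl adds. The fallback uses known chemistry and sets out from 14. DDQ (1.1 equiv, CH2Cl2, 4 Å MS, 0 °C) abstracts hydride from the methylene that is both allylic and benzylic to the electron-rich arene, and the primary hydroxyl traps the cation (dehydrogenative etherification) to give (1S)-1-[5-(2,5-dimethoxyphenyl)-2,5-dihydrofuran-3-yl]-4-methylpent-3-en-1-yl 3-methylbut-2-enoate F1. A second equivalent of DDQ at rt aromatizes this to (1S)-1-[5-(2,5-dimethoxyphenyl)furan-3-yl]-4-methylpent-3-en-1-yl 3-methylbut-2-enoate F2. Oxidative demethylation of F2 with (NH4)2Ce(NO3)6 in MeCN/H2O at 0 °C then gives 21, where the route ends.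

2. Step 2. The Lewis-acidic iodoaluminium reagent may isomerize or self-condense the β,γ-unsaturated aldehyde, or the adduct may equilibrate and lose the Z geometry. The fallback sets out from 6 and 3. Copper-catalysed benzylation (CuI, NaI, Cs2CO3, MeCN, rt) gives methyl 4-(2,5-dimethoxyphenyl)but-2-ynoate F3. Syn hydroalumination with DIBAL-H and N-methylmorpholine N-oxide (THF, 0 °C) gives methyl (2E)-2-(diisobutylalumanyl)-4-(2,5-dimethoxyphenyl)but-2-enoate F4 (aluminium cis to the new vinyl hydrogen). This adds to aldehyde 2 through its α-carbon (vinylalumination aldol) and gives 8 directly, so steps 2 to 4 are bypassed and the route is rejoined at 8.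

3. Step 7. The rate difference between the two enantiomers may be too small, because of the bulky silyloxymethyl group on the alkene, to give high enantiomeric purity at useful recovery. The fallback sets out from 10. Dess–Martin oxidation gives (2E)-1-{[tert-butyl(dimethyl)silyl]oxy}-2-[2-(2,5-dimethoxyphenyl)ethylidene]-6-methylhept-5-en-3-one F5. Corey–Bakshi–Shibata reduction with the (R)-methyl oxazaborolidine and catecholborane (toluene, −78 °C), the alkenyl group acting as the large substituent, should give the (S)-alcohol, which is 11.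

**Further compounds**

F1 | step 11 | (1S)-1-[5-(2,5-dimethoxyphenyl)-2,5-dihydrofuran-3-yl]-4-methylpent-3-en-1-yl 3-methylbut-2-enoate (both epimers at the ring CH) | CC(C)=CC[C@H](OC(=O)C=C(C)C)C1=CC(c2cc(OC)ccc2OC)OC1
F2 | step 11 | (1S)-1-[5-(2,5-dimethoxyphenyl)furan-3-yl]-4-methylpent-3-en-1-yl 3-methylbut-2-enoate | CC(C)=CC[C@H](OC(=O)C=C(C)C)c1coc(-c2cc(OC)ccc2OC)c1
F3 | step 2 | methyl 4-(2,5-dimethoxyphenyl)but-2-ynoate | COC(=O)C#CCc1cc(OC)ccc1OC
F4 | step 2 | methyl (2E)-2-(diisobutylalumanyl)-4-(2,5-dimethoxyphenyl)but-2-enoate | COC(=O)/C(=C\Cc1cc(OC)ccc1OC)[Al](CC(C)C)CC(C)C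
F5 | step 7 | (2E)-1-{[tert-butyl(dimethyl)silyl]oxy}-2-[2-(2,5-dimethoxyphenyl)ethylidene]-6-methylhept-5-en-3-one | CC(C)=CCC(=O)/C(CO[Si](C)(C)C(C)(C)C)=C/Cc1cc(OC)ccc1OC
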